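## The problem

The target 20 (C28H24O4) is a macrocyclic bis(bibenzyl). Four benzene rings are joined into one 18-membered ring by two CH2CH2 bridges (ring A to ring B, ring C to ring D) and two diaryl ether oxygens (ring B to ring C, ring D to ring A). Ring A is 1,2,4-trisubstituted (ether oxygen at C1, ethano chain at C2, OH at C4, para to the ether), ring B is a para-phenylene, ring C carries its ether oxygen at C3 and its OH at C4 relative to its chain, and ring D is a meta-phenylene. There is no stereocentre, so every selectivity question is regiochemical (which oxygen of ring C is arylated, where ring A carries its three substituents) or chemoselective. The para-phenylene ring B has to span the macrocycle, so ring closure competes with oligomerisation and must tolerate high dilution. The two phenols, one para and one ortho to an aryloxy group, make rings A and C easily oxidised once free; they are best carried masked and released last, whereas the diaryl ethers and the saturated bridges are robust. The ortho relationship of ether oxygen and chain on ring A makes a late aryl–oxygen coupling at that position hindered. The same feature opens the key step: C1 and C2 of ring A, with their oxygen and chain, are the two carbons of an aryloxy alkyne ArO–C≡C–CH2CH2Ar, and C3–C6, with an acyl carbon at C4 that can later be exchanged for OH, are the diene carbons of a 5-acyl 2-pyrone.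

## Retrosynthesis

**End game, 20 back to 15.** The ring C hydroxyl is kept as its methyl ether (19) until the last step. The ring A hydroxyl of 19 is traced through the aryl formate 18 to the aldehyde 17, then to the benzylic alcohol 16 and the methyl ester 15, so the ring A C4–O bond is exchanged for a C4–C bond. The neighbouring choice, carrying the ring A oxygen as an ether from the start, would demand an oxygen-substituted pyrone, which is electron-richer and a poor diene for the planned cycloaddition; the ester is what activates the pyrone. The forward Baeyer–Villiger step needs aryl rather than hydride migration, which the para aryloxy group of ring A should secure.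

**Macrocycle, 15 back to 13.** The 18-membered ring is opened at the bond between the ring C oxygen and C4 of ring B, giving the bromo phenol 14 and, with the phenol benzylated, 13. The other ether (ring D–O–ring A) is not cut here because it is to be made with ring A itself. Closing a CH2–CH2 bridge instead would need two extra carbonyl or phosphonium handles and a reduction on the macrocycle. The chosen cut leaves only an aryl bromide and a benzyl ether as spectators for the cycloaddition. The forward reaction is an intramolecular Ullmann etherification in which the only phenol and the only aryl halide of 14 are the two partners.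

**Ring A, 13 back to 10 and 11 (key disconnection).** Ring A is dismantled by cutting its C2–C3 and C1–C6 bonds, giving the aryl ynol ether 10 (ring D–O–C≡C–CH2CH2–ring B, with ring C attached to ring D) and methyl coumalate 11. The alternative of buying a 1,2,4-trisubstituted benzene and forging the ring D–O–ring A ether by cross-coupling ortho to the chain is the hindered coupling this cut avoids. The precursor 10 is linear and has no ring A at all, and 11 is a commercial pyrone. The forward step must be regioselective: ester para to the aryloxy group, chain meta to the ester.

**Ynol ether, 10 back to 5 and 8.** The O–C(sp) bond is cut, leading to the bibenzyl phenol 5 and the 1,1-dibromoalkene 8, joined through the bromoenol ether 9. The neighbouring cut, alkylation of an aryloxyacetylide with a phenethyl electrophile, is prone to elimination and is kept as a reserve. The forward coupling has to distinguish the alkenyl gem-dibromide from the aryl bromide of ring B.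

**Building blocks.** Phenol 5 is cut at the bibenzyl bridge into the phosphonium salt 2 (from commercial 3-hydroxybenzyl alcohol 1) and commercial O-benzylisovanillin 3, joined as the stilbene 4 and reduced without loss of the benzyl ether. Dibromoalkene 8 comes from the aldehyde 7, the oxidation product of commercial 3-(4-bromophenyl)propan-1-ol 6. The benzyl/methyl pattern of 3 already marks which ring C oxygen becomes the ether and which the phenol.

## Roads not taken

**Alternative 1:** The cut is the same ring B carbon–oxygen bond that the chosen route closes in step 9, but the forward step is an SNAr reaction. The ring C phenoxide of the open-chain fluoronitroarene A1 displaces fluoride ortho to a nitro group to give the macrocyclic nitro diaryl ether A2.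
- Merits: the closure is metal-free and mild, and it is among the most dependable ways to close a diaryl ether macrocycle. In reliability of ring closure it is better than an Ullmann reaction on an unactivated bromide.
- Weak points: the nitro group is a pure auxiliary and leaves only by reduction, diazotisation and hydrodediazoniation on the macrocycle. A1 has to be assembled from four pre-functionalised arenes by two olefination/hydrogenation sequences and an intermolecular Ullmann coupling at the hindered position ortho to the ring A chain.
- Comparison: step counts would be similar. The chosen plan sets against the better closure that no activating group has to be removed, that ring A and its hindered ether arise in one convergent step from 11, and that its own closure has a reserve variant.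

**Alternative 2:** Ring B is cut at two carbon–carbon bonds into a 2-aryloxybuta-1,3-diene on the ring C oxygen and an ethynyl ketone on the ring A side chain (A3). A thermal type 2 intramolecular Diels–Alder reaction would give the macrocyclic cyclohexadienyl ketone A4, forming ring B and the 18-membered ring at once.
- Merits: the largest gain in complexity per step, donor and acceptor matched for the para orientation, and a macrocyclisation by carbon–carbon bond formation. In bond economy it is better than the chosen plan, which uses its cycloaddition for ring A only and needs a separate ring closure.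
- Weak points: A4 still needs dehydrogenation of the cyclohexadiene and removal of the bridge ketone. The aryloxydiene and the terminal ynone are both sensitive and must coexist in A3. A cycloaddition through an 18-membered transition state must outrun intermolecular reaction at high dilution and high temperature.
- Comparison: the chosen plan sets against it an intermolecular Diels–Alder reaction that can be driven with excess 11 and gives the aromatic oxidation level directly, with standard chemistry elsewhere.

**Alternative 3:** The cut is the ring C carbon–oxygen bond of the ring B/ring C ether. Tl(NO3)3 in methanol oxidises the dibromophenol ring of the bis(dihalophenol) A5, the ring B phenol oxygen adds at a bromine-bearing ortho carbon, and zinc/acetic acid work-up gives the trihalogenated macrocycle A6.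
- Merits: the closure is biomimetic and non-basic, and it delivers the ortho-hydroxy diaryl ether of ring C with the phenol already free. In this respect it is better than the chosen route, which must carry a benzyl/methyl differentiation on ring C through most of its steps.
- Weak points: four halogens are installed and three removed later, trivalent thallium is needed in more than stoichiometric amount, and the electron-rich ring A ether is a competing oxidation site. A5 still requires the hindered ring A/ring D ether and both bridges.
- Comparison: the chosen plan sets against it the absence of thallium and halogen overhead, and a construction of ring A that no oxidative coupling offers.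

Key step: step 7

Assumption: 20 has no stereocentre; the stilbene 4 is carried as an E/Z mixture, and the transient lactone 12 is racemic (one enantiomer is written in its SMILES).

## Route

Step 1
Reactants: 1 3-hydroxybenzyl alcohol
Product: 2 (3-hydroxybenzyl)triphenylphosphonium bromide
Conditions: PPh3·HBr, MeCN, reflux
Reagents that add atoms: triphenylphosphine hydrobromide, [Br-].[PH+](c1ccccc1)(c1ccccc1)c1ccccc1
Why: Phosphonium salt formation by acid-promoted substitution of a benzylic alcohol; the hydrobromide supplies acid and nucleophile, water is the only by-product and the phenol is untouched.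

Step 2
Reactants: 2 (3-hydroxybenzyl)triphenylphosphonium bromide; 3 3-(benzyloxy)-4-methoxybenzaldehyde
Product: 4 3-{2-[3-(benzyloxy)-4-methoxyphenyl]ethenyl}phenol (E/Z mixture)
Conditions: KOtBu (2.2 equiv), THF, 0 °C to rt; aq. NH4Cl
Reagents that add atoms: none
Why: Wittig olefination with a semi-stabilised benzyl ylide; the second equivalent of base covers the phenol, whose phenoxide is meta to the ylide carbon and does not disturb it, and the E/Z ratio is irrelevant because the double bond is reduced next.

Step 3
Reactants: 4 3-{2-[3-(benzyloxy)-4-methoxyphenyl]ethenyl}phenol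
Product: 5 3-{2-[3-(benzyloxy)-4-methoxyphenyl]ethyl}phenol
Conditions: TsNHNH2, NaOAc, DME/H2O, reflux
Reagents that add atoms: none
Why: Diimide reduction saturates both stilbene isomers by concerted transfer of two hydrogens and, unlike hydrogenation over Pd/C, cannot hydrogenolyse the benzyl ether.

Step 4
Reactants: 6 3-(4-bromophenyl)propan-1-ol
Product: 7 3-(4-bromophenyl)propanal
Conditions: Dess–Martin periodinane, NaHCO3, CH2Cl2, 0 °C to rt
Reagents that add atoms: none
Why: Dess–Martin oxidation of a primary alcohol stops at the aldehyde under buffered, non-aqueous conditions; the aryl bromide is inert.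

Step 5
Reactants: 7 3-(4-bromophenyl)propanal
Product: 8 1-bromo-4-(4,4-dibromobut-3-en-1-yl)benzene
Conditions: CBr4, PPh3, CH2Cl2, 0 °C
Reagents that add atoms: carbon tetrabromide, BrC(Br)(Br)Br
Why: Dibromomethylenation of an aldehyde, the first stage of the Corey–Fuchs sequence, through the ylide Ph3P=CBr2; an unhindered aliphatic aldehyde reacts at 0 °C.

Step 6
Reactants: 5 3-{2-[3-(benzyloxy)-4-methoxyphenyl]ethyl}phenol; 8 1-bromo-4-(4,4-dibromobut-3-en-1-yl)benzene
Product: 10 1-{[4-(4-bromophenyl)but-1-yn-1-yl]oxy}-3-{2-[3-(benzyloxy)-4-methoxyphenyl]ethyl}benzene, via (Z)-bromoenol ether 9 (not isolated)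
Conditions: 8 (1.5 equiv), CuI (10 mol %), 2,2'-bipyridine (20 mol %), K3PO4, toluene, 110 °C; filter, concentrate; then KOtBu, 1,4-dioxane, rt
Reagents that add atoms: none
Why: Copper-catalysed cross-coupling of a phenol with a 1,1-dibromo-1-alkene occurs at the more accessible C–Br bond trans to the alkyl chain and gives the (Z)-1-bromoenol ether 9, whose vinylic hydrogen is anti to the remaining bromine, so KOtBu effects anti-dehydrobromination to the aryl ynol ether. The alkenyl gem-dibromide should react well before the ring B aryl bromide under this ligand system, and the excess of 8 suppresses double substitution to a ketene acetal.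

Step 7
Reactants: 10 1-{[4-(4-bromophenyl)but-1-yn-1-yl]oxy}-3-{2-[3-(benzyloxy)-4-methoxyphenyl]ethyl}benzene; 11 methyl coumalate (methyl 2-oxo-2H-pyran-5-carboxylate)
Product: 13 methyl 4-(3-{2-[3-(benzyloxy)-4-methoxyphenyl]ethyl}phenoxy)-3-[2-(4-bromophenyl)ethyl]benzoate, via bicyclic lactone 12 (not isolated)
Conditions: 11 (2–3 equiv, in portions), dry toluene, 150 °C, sealed tube, acid-free glassware
Reagents that add atoms: none
Why: Inverse-electron-demand Diels–Alder reaction between the electron-poor diene of 11 (C3=C4–C5=C6) and the electron-rich alkyne of 10, followed by retro-[4+2] loss of CO2 from the bridged lactone 12; the closest known reaction type is the cycloaddition of methyl coumalate with enol ethers, ketene acetals, ynamines and simple alkynes, which gives para-substituted benzoates after CO2 extrusion. Ring A is closed by an intermolecular [4+2] cycloaddition that forms two carbon–carbon bonds (pyrone C6 to the chain-bearing alkyne carbon, pyrone C3 to the aryloxy-bearing alkyne carbon), and because the dienophile is an alkyne the diene left after decarboxylation is already the benzene ring. The two bridgehead stereocentres of 12 are transient and vanish on aromatisation, so 13 has none. The selectivity needed is regiochemical: C6 of 11, β to the ester and δ to the lactone carbonyl, carries the largest LUMO coefficient, and the alkyne carbon remote from oxygen carries the largest HOMO coefficient, so these two bond first and the ester ends para to the aryloxy group and meta to the chain. An aryl ynol ether has no O-alkyl hydrogen for retro-ene loss of an alkene, so it should survive the temperature this moderately activated alkyne needs, and exclusion of acid and water prevents its hydration to an aryl ester. The aryl bromide, benzyl ether and methyl ether are spectators under purely thermal conditions.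

Step 8
Reactants: 13 methyl 4-(3-{2-[3-(benzyloxy)-4-methoxyphenyl]ethyl}phenoxy)-3-[2-(4-bromophenyl)ethyl]benzoate
Product: 14 methyl 3-[2-(4-bromophenyl)ethyl]-4-{3-[2-(3-hydroxy-4-methoxyphenyl)ethyl]phenoxy}benzoate
Conditions: BCl3, pentamethylbenzene, CH2Cl2, −78 °C; MeOH
Reagents that add atoms: none
Why: Lewis-acid debenzylation of an aryl benzyl ether with a non-basic cation scavenger; at −78 °C only the benzyl–oxygen bond ionises, so the methyl ether, the ester, the diaryl ether and the aryl bromide (which hydrogenolysis would endanger) remain.

Step 9
Reactants: 14 methyl 3-[2-(4-bromophenyl)ethyl]-4-{3-[2-(3-hydroxy-4-methoxyphenyl)ethyl]phenoxy}benzoate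
Product: 15 macrocyclic methyl ester: the 18-membered ring A–CH2CH2–ring B–O–ring C–CH2CH2–ring D–O cycle with CO2Me on ring A para to its ether oxygen and OMe on ring C ortho to its ether oxygen
Conditions: CuI, N,N-dimethylglycine hydrochloride, Cs2CO3, 1,4-dioxane, 100 °C, slow syringe-pump addition of 14 (final ca. 2 mM)
Reagents that add atoms: none
Why: Intramolecular ligand-accelerated Ullmann diaryl ether synthesis closing the 18-membered ring between the ring C phenoxide and C4 of ring B; the only phenol and the only aryl halide of 14 are the two partners, high dilution favours ring closure over oligomerisation, and the methyl ester tolerates anhydrous carbonate.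

Step 10
Reactants: 15 macrocyclic methyl ester
Product: 16 macrocyclic benzylic alcohol (CH2OH on ring A in place of CO2Me)
Conditions: i-Bu2AlH, CH2Cl2, −78 to 0 °C; aq. potassium sodium tartrate
Reagents that add atoms: none
Why: Hydride reduction of an aryl ester to the primary benzylic alcohol; ethers and the macrocycle are inert.

Step 11
Reactants: 16 macrocyclic benzylic alcohol
Product: 17 macrocyclic aldehyde (CHO on ring A para to the ether oxygen)
Conditions: MnO2, CH2Cl2, rt
Reagents that add atoms: none
Why: Activated MnO2 oxidises benzylic alcohols selectively and stops at the aldehyde.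

Step 12
Reactants: 17 macrocyclic aldehyde
Product: 19 macrocyclic ring A phenol with ring C methyl ether, via aryl formate 18 (not isolated)
Conditions: mCPBA, CH2Cl2, 0 °C to rt; then K2CO3, MeOH, rt
Reagents that add atoms: mCPBA (3-chloroperoxybenzoic acid), OOC(=O)c1cccc(Cl)c1
Why: Baeyer–Villiger (Dakin-type) oxidation of an aryl aldehyde; the aryloxy group para to the formyl group makes ring A the better migrating group in the Criegee intermediate, and the resulting formate 18 is methanolysed in the same flask.

Step 13
Reactants: 19 macrocyclic ring A phenol with ring C methyl ether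
Product: 20 target macrocycle (CNP0135015.0)
Conditions: BBr3, CH2Cl2, −78 °C to rt; H2O
Reagents that add atoms: none
Why: BBr3 cleavage of the aryl methyl ether at the methyl–oxygen bond; diaryl ethers and the bibenzyl bridges are not attacked.

## Compound list

1 | 3-hydroxybenzyl alcohol | OCc1cccc(O)c1 | starting material
2 | (3-hydroxybenzyl)triphenylphosphonium bromide | [Br-].Oc1cccc(C[P+](c2ccccc2)(c2ccccc2)c2ccccc2)c1 | intermediate
3 | 3-(benzyloxy)-4-methoxybenzaldehyde | COc1ccc(C=O)cc1OCc1ccccc1 | starting material
4 | 3-{2-[3-(benzyloxy)-4-methoxyphenyl]ethenyl}phenol (E/Z mixture, no descriptor written) | Oc1cccc(C=Cc2ccc(OC)c(OCc3ccccc3)c2)c1 | intermediate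
5 | 3-{2-[3-(benzyloxy)-4-methoxyphenyl]ethyl}phenol | Oc1cccc(CCc2ccc(OC)c(OCc3ccccc3)c2)c1 | intermediate
6 | 3-(4-bromophenyl)propan-1-ol | OCCCc1ccc(Br)cc1 | starting material
7 | 3-(4-bromophenyl)propanal | O=CCCc1ccc(Br)cc1 | intermediate
8 | 1-bromo-4-(4,4-dibromobut-3-en-1-yl)benzene | BrC(Br)=CCCc1ccc(Br)cc1 | intermediate
9 | 1-{[(1Z)-1-bromo-4-(4-bromophenyl)but-1-en-1-yl]oxy}-3-{2-[3-(benzyloxy)-4-methoxyphenyl]ethyl}benzene | Br/C(Oc1cccc(CCc2ccc(OC)c(OCc3ccccc3)c2)c1)=C\CCc1ccc(Br)cc1 | intermediate (not isolated)
10 | 1-{[4-(4-bromophenyl)but-1-yn-1-yl]oxy}-3-{2-[3-(benzyloxy)-4-methoxyphenyl]ethyl}benzene | Brc1ccc(CCC#COc2cccc(CCc3ccc(OC)c(OCc4ccccc4)c3)c2)cc1 | intermediate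
11 | methyl coumalate (methyl 2-oxo-2H-pyran-5-carboxylate) | COC(=O)C1=COC(=O)C=C1 | starting material
12 | methyl 5-(3-{2-[3-(benzyloxy)-4-methoxyphenyl]ethyl}phenoxy)-6-[2-(4-bromophenyl)ethyl]-3-oxo-2-oxabicyclo[2.2.2]octa-5,7-diene-7-carboxylate (racemic bridged lactone) | O=C1O[C@H]2C(C(=O)OC)=C[C@@H]1C(Oc3cccc(CCc4ccc(OC)c(OCc5ccccc5)c4)c3)=C2CCc1ccc(Br)cc1 | intermediate (not isolated)
13 | methyl 4-(3-{2-[3-(benzyloxy)-4-methoxyphenyl]ethyl}phenoxy)-3-[2-(4-bromophenyl)ethyl]benzoate | COC(=O)c1ccc(Oc2cccc(CCc3ccc(OC)c(OCc4ccccc4)c3)c2)c(CCc2ccc(Br)cc2)c1 | intermediate
14 | methyl 3-[2-(4-bromophenyl)ethyl]-4-{3-[2-(3-hydroxy-4-methoxyphenyl)ethyl]phenoxy}benzoate | COC(=O)c1ccc(Oc2cccc(CCc3ccc(OC)c(O)c3)c2)c(CCc2ccc(Br)cc2)c1 | intermediate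
15 | macrocyclic methyl ester (CO2Me on ring A para to the ether oxygen, OMe on ring C) | COC(=O)c1ccc2c(c1)CCc1ccc(cc1)Oc1cc(ccc1OC)CCc1cccc(c1)O2 | intermediate
16 | macrocyclic benzylic alcohol (CH2OH on ring A, OMe on ring C) | OCc1ccc2c(c1)CCc1ccc(cc1)Oc1cc(ccc1OC)CCc1cccc(c1)O2 | intermediate
17 | macrocyclic aldehyde (CHO on ring A, OMe on ring C) | O=Cc1ccc2c(c1)CCc1ccc(cc1)Oc1cc(ccc1OC)CCc1cccc(c1)O2 | intermediate
18 | macrocyclic aryl formate (OCHO on ring A, OMe on ring C) | O=COc1ccc2c(c1)CCc1ccc(cc1)Oc1cc(ccc1OC)CCc1cccc(c1)O2 | intermediate (not isolated)
19 | macrocyclic phenol (OH on ring A, OMe on ring C) | Oc1ccc2c(c1)CCc1ccc(cc1)Oc1cc(ccc1OC)CCc1cccc(c1)O2 | intermediate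
20 | target macrocycle, CNP0135015.0 (OH on ring A para to its ether oxygen, OH on ring C ortho to its ether oxygen) | Oc1ccc2c(c1)CCc1ccc(cc1)Oc1cc(ccc1O)CCc1cccc(c1)O2 | target

## Step count and risks

Total step count: 13. Longest linear sequence: 11 steps (steps 1, 2, 3, 6, 7, 8, 9, 10, 11, 12, 13, starting from 1).

**Step 7 (key step).** An aryloxy alkyne is a weaker donor than the ynamines and ketene acetals that react readily with 11, and it has not itself been used in this cycloaddition. The most likely failure is therefore slow cycloaddition, with hydration or oligomerisation of the ynol ether and thermal self-reaction of 11 taking over at the temperature required. The second concern is incomplete regiocontrol, with the oxygen-bearing alkyne carbon bonding to pyrone C6. The fallback buys ring A instead of building it and runs from 5 to 13. Phenol 5 is arylated by SNAr with methyl 4-fluoro-3-formylbenzoate (K2CO3, DMF, 80 °C; fluoride activated by the ortho formyl and para ester groups) to give methyl 4-(3-{2-[3-(benzyloxy)-4-methoxyphenyl]ethyl}phenoxy)-3-formylbenzoate F1. Wittig reaction with the ylide of (4-bromobenzyl)triphenylphosphonium bromide (KOtBu, THF) gives methyl 4-(3-{2-[3-(benzyloxy)-4-methoxyphenyl]ethyl}phenoxy)-3-[2-(4-bromophenyl)ethenyl]benzoate F2 as an E/Z mixture. Diimide reduction (TsNHNH2, NaOAc) returns to the route at 13.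

**Step 6.** Three processes can erode it: competing copper-mediated arylation of the phenol at the ring B aryl bromide, a second substitution to a ketene acetal, and base-induced migration of the triple bond to an allenyl ether during the elimination. The fallback runs from 5 to 10 and forms the O–C(sp) bond before the chain is attached. Phenol 5 is added to trichloroethylene (K2CO3, DMF, 70 °C) to give the (E)-1,2-dichlorovinyl ether F3. n-BuLi (2 equiv, THF, −78 to −40 °C) converts it by elimination and chlorine–lithium exchange into the lithium aryloxyacetylide F4. This is alkylated at low temperature with 2-(4-bromophenyl)ethyl trifluoromethanesulfonate F5 (from commercial 2-(4-bromophenyl)ethanol, Tf2O and 2,6-lutidine), rejoining the route at 10. The aryl bromide enters only after all n-BuLi is consumed.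

**Step 9.** Oxidative addition into an unactivated, para-alkylated aryl bromide is slow, so oligomerisation and protodebromination can overtake closure of the 18-membered ring. The fallback runs from 14 to 15 and reverses the polarity of ring B. Palladium-catalysed borylation of 14 with tetrahydroxydiboron (Pd(OAc)2, XPhos, KOAc, EtOH, 80 °C) gives the boronic acid methyl 3-[2-(4-boronophenyl)ethyl]-4-{3-[2-(3-hydroxy-4-methoxyphenyl)ethyl]phenoxy}benzoate F6. The ring is then closed by Chan–Lam coupling (Cu(OAc)2, Et3N, 4 Å molecular sieves, CH2Cl2, air, rt, high dilution), an oxidative arylation of the phenol by divalent copper at room temperature, arriving at 15.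

**Step 12.** Hydride instead of aryl migration would give the carboxylic acid, and the peracid may attack the electron-rich rings of the macrocycle. The fallback runs from 15 to 19 and replaces steps 10 to 12. Ester 15 is treated with MeMgBr (THF, 0 °C) to give the tertiary alcohol F7 (2-hydroxypropan-2-yl group on ring A). H2O2 and BF3·OEt2 (CH2Cl2, 0 °C) convert it through the cumyl-type hydroperoxide F8 in a Hock rearrangement into 19 and acetone. Only aryl or methyl can migrate there, and aryl migrates preferentially.

## Further compounds

F1 | step 7 | methyl 4-(3-{2-[3-(benzyloxy)-4-methoxyphenyl]ethyl}phenoxy)-3-formylbenzoate | COC(=O)c1ccc(Oc2cccc(CCc3ccc(OC)c(OCc4ccccc4)c3)c2)c(C=O)c1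
F2 | step 7 | methyl 4-(3-{2-[3-(benzyloxy)-4-methoxyphenyl]ethyl}phenoxy)-3-[2-(4-bromophenyl)ethenyl]benzoate (E/Z mixture) | COC(=O)c1ccc(Oc2cccc(CCc3ccc(OC)c(OCc4ccccc4)c3)c2)c(C=Cc2ccc(Br)cc2)c1
F3 | step 6 | 1-{[(E)-1,2-dichloroethenyl]oxy}-3-{2-[3-(benzyloxy)-4-methoxyphenyl]ethyl}benzene | Cl/C=C(/Cl)Oc1cccc(CCc2ccc(OC)c(OCc3ccccc3)c2)c1
F4 | step 6 | lithium aryloxyacetylide of 5 (lithium 2-(3-{2-[3-(benzyloxy)-4-methoxyphenyl]ethyl}phenoxy)ethynide) | [Li]C#COc1cccc(CCc2ccc(OC)c(OCc3ccccc3)c2)c1
F5 | step 6 | 2-(4-bromophenyl)ethyl trifluoromethanesulfonate | FC(F)(F)S(=O)(=O)OCCc1ccc(Br)cc1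
F6 | step 9 | methyl 3-[2-(4-boronophenyl)ethyl]-4-{3-[2-(3-hydroxy-4-methoxyphenyl)ethyl]phenoxy}benzoate | COC(=O)c1ccc(Oc2cccc(CCc3ccc(OC)c(O)c3)c2)c(CCc2ccc(cc2)B(O)O)c1
F7 | step 12 | macrocyclic tertiary alcohol (2-hydroxypropan-2-yl on ring A, OMe on ring C) | CC(C)(O)c1ccc2c(c1)CCc1ccc(cc1)Oc1cc(ccc1OC)CCc1cccc(c1)O2
F8 | step 12 | macrocyclic cumyl-type hydroperoxide (2-hydroperoxypropan-2-yl on ring A, OMe on ring C) | CC(C)(OO)c1ccc2c(c1)CCc1ccc(cc1)Oc1cc(ccc1OC)CCc1cccc(c1)O2
A1 | alternative 1 | open-chain fluoronitroarene phenol | COc1ccc(Oc2cccc(c2)CCc2ccc(OC)c(O)c2)c(c1)CCc1ccc(F)c(c1)[N+](=O)[O-]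
A2 | alternative 1 | macrocyclic nitro diaryl ether di-O-methyl ether | COc1ccc2c(c1)CCc1ccc(c(c1)[N+](=O)[O-])Oc1cc(ccc1OC)CCc1cccc(c1)O2
A3 | alternative 2 | open-chain 2-aryloxybutadiene ethynyl ketone | C=CC(=C)Oc1cc(ccc1OC)CCc1cccc(c1)Oc1ccc(OC)cc1CC(=O)C#C
A4 | alternative 2 | macrocyclic cyclohexadienyl ketone | COc1ccc2c(c1)CC(=O)C1=CCC(=CC1)Oc1cc(ccc1OC)CCc1cccc(c1)O2
A5 | alternative 3 | open-chain bis(dihalophenol) | COc1ccc(Oc2cccc(c2)CCc2cc(Br)c(O)c(Br)c2)c(c1)CCc1cc(Cl)c(O)c(Cl)c1
A6 | alternative 3 | trihalogenated macrocycle with free ring C phenol | COc1ccc2c(c1)CCc1cc(Cl)c(c(Cl)c1)Oc1cc(cc(Br)c1O)CCc1cccc(c1)O2
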